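**Retrosynthetic overview**
1. The exocyclic methylene comes from a C8 ketone by Wittig reaction. Base first equilibrates C9 to the trans four/nine ring fusion.
2. Pyran ring: norflavesone (an acylfilicinic acid) is joined to a masked C5 aldehyde by Knoevenagel condensation and hydride transfer. The C4 tertiary alcohol then closes the ring, and its C–O bond is never broken.
3. Nine-membered ring (key steps): two ring expansions of a cyclobutane-fused cyclohexanone. A Baeyer–Villiger 1,2-shift moves quaternary C4 from C8 to oxygen (six to seven, retention). A SmI2-driven O-to-C acyl transfer by C7 follows (seven to nine).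
4. C4 and C5 are set before any medium ring exists, because the target has the C4/C5 configuration of the less accessible caryophyllene face. They are set by a new amine-catalysed Mukaiyama–Michael addition of a fully substituted silyl enol ether to fumaraldehyde mono(dimethyl acetal).
5. Ring order: cyclobutane plus six-membered ring (enone/isobutene photocycloaddition), lactone, nine-membered carbocycle, pyran. The acylfilicinic ring is built separately from methyl isobutyrate, diketene and isobutyryl chloride.

Convention: terpene carbons keep the bicyclo[7.2.0]undecane (caryophyllane) locants C1–C11 in the text. C1′ is the carbon that ends as the pyran CH2.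
Assumption: C9 is carried as the cis-fused epimer from 4 to 22, and the SMILES show that epimer. It is corrected in the last step.

**Step 1**
Reactants: 1 cyclohex-2-en-1-one; 2 2-methylpropene
Product: 4 (1R,6R)-7,7-dimethylbicyclo[4.2.0]octan-2-one (cis-fused), via trans-fused photoadduct 3 (not isolated)
Conditions: AlBr3 adduct of the B-(2,4,6-trifluorophenyl)-1,3,2-oxazaborolidine of α,α-bis(3,5-dimethylphenyl)prolinol (50 mol%, the enantiomer that gives 6R), 2 (excess), CH2Cl2, −75 °C, hν 366 nm; then basic Al2O3
Reagents that add atoms: none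
Why: This is a Lewis-acid-mediated enone–alkene [2+2] photocycloaddition that runs stepwise through a triplet 1,4-diradical; the chiral Lewis acid covers one enone face and sets C1 (octanone C6), head-to-tail addition puts CMe2 next to C1, and alumina epimerises the strained trans isomer at C9 to the cis ketone.

**Step 2**
Reactants: 4 (1R,6R)-7,7-dimethylbicyclo[4.2.0]octan-2-one
Product: 5 (1R,6R)-7,7-dimethyl-3-methylidenebicyclo[4.2.0]octan-2-one
Conditions: (CH2O)n, i-Pr2NH·CF3CO2H, CF3CO2H (10 mol%), THF, reflux
Reagents that add atoms: paraformaldehyde (as formaldehyde), C=O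
Why: In this Mannich-type α-methylenation only C4 carries the two α-hydrogens that addition–elimination needs, so the future C4 methyl carbon enters regiospecifically and no stereocentre is touched.

**Step 3**
Reactants: 5 (1R,6R)-7,7-dimethyl-3-methylidenebicyclo[4.2.0]octan-2-one
Product: 6 triethyl{[(1R,6R)-3,7,7-trimethylbicyclo[4.2.0]oct-2-en-2-yl]oxy}silane
Conditions: Et3SiH, RhCl(PPh3)3 (0.5 mol%), benzene, 50 °C
Reagents that add atoms: triethylsilane, CC[SiH](CC)CC
Why: Rhodium-catalysed 1,4-hydrosilylation of the enone fixes the enol double bond between C8 and C4 with no competition from C9, and any enone that has isomerised to the endocyclic form gives the same product.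

**Step 4**
Reactants: 6 triethyl{[(1R,6R)-3,7,7-trimethylbicyclo[4.2.0]oct-2-en-2-yl]oxy}silane; 7 (E)-4,4-dimethoxybut-2-enal (fumaraldehyde with one aldehyde carried as its dimethyl acetal protecting group)
Product: 8 (3S)-4,4-dimethoxy-3-[(1R,3S,6R)-3,7,7-trimethyl-2-oxobicyclo[4.2.0]octan-3-yl]butanal
Conditions: (2R,5R)-5-benzyl-2-tert-butyl-3-methylimidazolidin-4-one (20 mol%), 2,4-dinitrobenzoic acid (20 mol%), H2O (2 equiv), CH2Cl2, −20 to 4 °C
Reagents that add atoms: none
Why: Proposed new method: an iminium-catalysed Mukaiyama–Michael addition in which a fully substituted, non-aromatic cyclic silyl enol ether is the donor, so that quaternary C4 and tertiary C5 are joined in one step; the amine condenses with 7 to an E-iminium ion whose acetal-bearing β-carbon is strongly electrophilic and whose one face is covered by the benzyl group, which fixes C5 (the catalyst enantiomer is chosen by analogy with known conjugate additions to crotonaldehyde); 6 can be reached only on its convex face, anti to the pseudoaxial cyclobutane CH2 on C9, which fixes C4 with the new chain trans to the four-membered ring; water takes up the silyl group and hydrolyses the enamine, and material from the minor enantiomer of 4 becomes a separable diastereomer; the closest known reactions are the amine-catalysed Mukaiyama–Michael additions of 5-substituted 2-silyloxyfurans and of aryl ketone silyl enol ethers to enals.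

**Step 5**
Reactants: 8 (3S)-4,4-dimethoxy-3-[(1R,3S,6R)-3,7,7-trimethyl-2-oxobicyclo[4.2.0]octan-3-yl]butanal
Product: 9 (1R,3S,6R)-3-[(2S)-4-hydroxy-1,1-dimethoxybutan-2-yl]-3,7,7-trimethylbicyclo[4.2.0]octan-2-one
Conditions: NaBH4, MeOH, −40 °C
Reagents that add atoms: none
Why: In this chemoselective borohydride reduction the unhindered C7 aldehyde reacts far faster than the C8 ketone, which is flanked by a quaternary carbon and a ring-fusion carbon.

**Step 6**
Reactants: 9 (1R,3S,6R)-3-[(2S)-4-hydroxy-1,1-dimethoxybutan-2-yl]-3,7,7-trimethylbicyclo[4.2.0]octan-2-one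
Product: 10 (1R,3S,6R)-3-[(2S)-4-bromo-1,1-dimethoxybutan-2-yl]-3,7,7-trimethylbicyclo[4.2.0]octan-2-one
Conditions: CBr4, PPh3, 2,6-lutidine, CH2Cl2, 0 °C
Reagents that add atoms: tetrabromomethane, BrC(Br)(Br)Br
Why: The Appel reaction of a primary alcohol runs under near-neutral conditions that spare the acetal, and a bromide (unlike an iodide) survives the peracid of the next step.

**Step 7**
Reactants: 10 (1R,3S,6R)-3-[(2S)-4-bromo-1,1-dimethoxybutan-2-yl]-3,7,7-trimethylbicyclo[4.2.0]octan-2-one
Product: 11 (1R,4S,7R)-4-[(2S)-4-bromo-1,1-dimethoxybutan-2-yl]-4,8,8-trimethyl-3-oxabicyclo[5.2.0]nonan-2-one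
Conditions: mCPBA (3 equiv), CH2Cl2, 23 °C, dark
Reagents that add atoms: mCPBA, O=C(OO)c1cccc(Cl)c1
Why: The Baeyer–Villiger oxidation is a carbon-to-oxygen 1,2-shift and the first ring expansion (six to seven); fully substituted C4 migrates in preference to the cyclobutyl CH (C9) and does so with retention, so the C4–O bond of the target is made with the configuration set in step 4.

**Step 8**
Reactants: 11 (1R,4S,7R)-4-[(2S)-4-bromo-1,1-dimethoxybutan-2-yl]-4,8,8-trimethyl-3-oxabicyclo[5.2.0]nonan-2-one
Product: 12 (1R,4S,5S,8S,9R)-5-(dimethoxymethyl)-4,11,11-trimethyl-4,8-epoxybicyclo[7.2.0]undecan-8-ol (transannular hemiketal of the 4-hydroxy-8-ketone)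
Conditions: SmI2 (2.5 equiv), HMPA, THF, 0 °C; pH 7 buffer
Reagents that add atoms: none
Why: In this samarium Barbier-type intramolecular nucleophilic acyl substitution the C7 organosamarium attacks the lactone carbonyl C8 through a six-membered transition state, and transferring the acyl group from O to C turns the seven-membered lactone into the nine-membered carbocycle (second ring expansion); the tetrahedral adduct is kept as the bridged hemiketal, which prevents over-reduction, and its C8 configuration is fixed by the bridge.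

**Step 9**
Reactants: 13 methyl 2-methylpropanoate; 14 diketene (4-methylideneoxetan-2-one)
Product: 16 2,2-dimethylcyclohexane-1,3,5-trione (filicinic acid), via dioxo ester 15 (not isolated)
Conditions: LiN(i-Pr)2 (1.05 equiv), THF, −78 °C; 14; then LiN(i-Pr)2 (1.2 equiv), −78 to 40 °C; aq. HCl
Reagents that add atoms: none
Why: Acetoacetylation of the ester enolate by acyl–oxygen opening of diketene is followed by Dieckmann-type Claisen cyclisation of the 1,3-diketone dianion through its terminal carbon, driven by formation of the very stable triketone anion.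

**Step 10**
Reactants: 16 2,2-dimethylcyclohexane-1,3,5-trione; 17 2-methylpropanoyl chloride
Product: 19 3,5-dihydroxy-6,6-dimethyl-2-(2-methylpropanoyl)cyclohexa-2,4-dien-1-one (norflavesone), via enol isobutyrate 18 (not isolated)
Conditions: Et3N, CH2Cl2, 0 °C; then 4-(dimethylamino)pyridine (20 mol%), 40 °C; aq. HCl
Reagents that add atoms: none
Why: O-acylation is followed by nucleophile-catalysed O-to-C acyl migration (Fries-type), the standard route to 2-acyl-1,3-diones; the two CH2 sites of 16 are equivalent, and the chelated product is too poor a nucleophile to react twice.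

**Step 11**
Reactants: 12 hemiketal acetal; 19 norflavesone
Product: 22 (1R,4S,5R,9R) C8 ketone (the 8-oxo analogue of the target with cis four/nine fusion), via alkylidene triketone 20 (not isolated), via alkylated triketone hemiketal 21 (not isolated)
Conditions: diethyl 2,6-dimethyl-1,4-dihydropyridine-3,5-dicarboxylate (1.3 equiv), TsOH·H2O (15 mol%), MeCN, 23 °C; then toluene, 4 Å MS, 70 °C
Reagents that add atoms: none
Why: Acid-catalysed Knoevenagel condensation of the acetal (through its oxocarbenium ion) with the C–H acidic triketone is followed by Hantzsch-ester transfer hydrogenation of the alkylidene triketone (reductive alkylation) and then dehydrative enol-ether formation; in the last stage the hemiketal opens and the C4 hydroxyl adds to the non-chelated carbonyl next to CMe2, so the C4–O bond is never broken and C4 and C5 keep their configuration.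

**Step 12**
Reactants: 22 (1R,4S,5R,9R) C8 ketone
Product: 24 target CNP0497637.1 (1R,4S,5R,9S), via trans-fused ketone 23 (not isolated)
Conditions: Ph3PCH3Br (6 equiv), KOt-Bu (5.5 equiv), toluene/THF, 23 °C; add 22, 23 to 60 °C; aq. NH4Cl
Reagents that add atoms: methyltriphenylphosphonium bromide, C[P+](c1ccccc1)(c1ccccc1)c1ccccc1.[Br-]
Why: Excess base first equilibrates C9 through the C8 enolate to the more stable trans-fused bicyclo[7.2.0]undecanone, which sets C9 as S; the triketone is shielded as its delocalised enolate, and Wittig methylenation of the only electrophilic carbonyl left installs the exocyclic alkene.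

**Compound list**
1 | cyclohex-2-en-1-one | O=C1C=CCCC1 | starting material
2 | 2-methylpropene | C=C(C)C | starting material
3 | (1S,6R)-7,7-dimethylbicyclo[4.2.0]octan-2-one (trans-fused) | O=C1CCC[C@@H]2[C@@H]1CC2(C)C | intermediate
4 | (1R,6R)-7,7-dimethylbicyclo[4.2.0]octan-2-one (cis-fused) | O=C1CCC[C@@H]2[C@H]1CC2(C)C | intermediate
5 | (1R,6R)-7,7-dimethyl-3-methylidenebicyclo[4.2.0]octan-2-one | O=C1C(=C)CC[C@@H]2[C@H]1CC2(C)C | intermediate
6 | triethyl{[(1R,6R)-3,7,7-trimethylbicyclo[4.2.0]oct-2-en-2-yl]oxy}silane | CC[Si](CC)(CC)OC1=C(C)CC[C@@H]2[C@H]1CC2(C)C | intermediate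
7 | (E)-4,4-dimethoxybut-2-enal | COC(OC)/C=C/C=O | starting material
8 | (3S)-4,4-dimethoxy-3-[(1R,3S,6R)-3,7,7-trimethyl-2-oxobicyclo[4.2.0]octan-3-yl]butanal | O=C1[C@](C)([C@H](CC=O)C(OC)OC)CC[C@@H]2[C@H]1CC2(C)C | intermediate
9 | (1R,3S,6R)-3-[(2S)-4-hydroxy-1,1-dimethoxybutan-2-yl]-3,7,7-trimethylbicyclo[4.2.0]octan-2-one | O=C1[C@](C)([C@H](CCO)C(OC)OC)CC[C@@H]2[C@H]1CC2(C)C | intermediate
10 | (1R,3S,6R)-3-[(2S)-4-bromo-1,1-dimethoxybutan-2-yl]-3,7,7-trimethylbicyclo[4.2.0]octan-2-one | O=C1[C@](C)([C@H](CCBr)C(OC)OC)CC[C@@H]2[C@H]1CC2(C)C | intermediate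
11 | (1R,4S,7R)-4-[(2S)-4-bromo-1,1-dimethoxybutan-2-yl]-4,8,8-trimethyl-3-oxabicyclo[5.2.0]nonan-2-one | O=C1O[C@](C)([C@H](CCBr)C(OC)OC)CC[C@@H]2[C@H]1CC2(C)C | intermediate
12 | (1R,4S,5S,8S,9R)-5-(dimethoxymethyl)-4,11,11-trimethyl-4,8-epoxybicyclo[7.2.0]undecan-8-ol | O[C@@]12CC[C@H](C(OC)OC)[C@@](C)(O1)CC[C@@H]3[C@H]2CC3(C)C | intermediate
13 | methyl 2-methylpropanoate | COC(=O)C(C)C | starting material
14 | diketene | C=C1CC(=O)O1 | starting material
15 | methyl 2,2-dimethyl-3,5-dioxohexanoate | COC(=O)C(C)(C)C(=O)CC(C)=O | intermediate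
16 | 2,2-dimethylcyclohexane-1,3,5-trione (filicinic acid) | CC1(C)C(=O)CC(=O)CC1=O | intermediate
17 | 2-methylpropanoyl chloride | CC(C)C(=O)Cl | starting material
18 | 4,4-dimethyl-3,5-dioxocyclohex-1-en-1-yl 2-methylpropanoate | CC(C)C(=O)OC1=CC(=O)C(C)(C)C(=O)C1 | intermediate
19 | 3,5-dihydroxy-6,6-dimethyl-2-(2-methylpropanoyl)cyclohexa-2,4-dien-1-one (norflavesone) | CC(C)C(=O)C1=C(O)C=C(O)C(C)(C)C1=O | intermediate
20 | Knoevenagel product: hemiketal of 12 with C1′H= joined to the ring CH carbon of 19 (5R; alkene geometry open) | O[C@@]12CC[C@H](C=C4C(=O)C(C)(C)C(=O)C(C(=O)C(C)C)=C4O)[C@@](C)(O1)CC[C@@H]3[C@H]2CC3(C)C | intermediate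
21 | reduced product: the same hemiketal with a C1′H2 link to the triketone (1R,4S,5R,8S,9R) | O[C@@]12CC[C@H](CC4=C(O)C(C)(C)C(=O)C(C(=O)C(C)C)=C4O)[C@@](C)(O1)CC[C@@H]3[C@H]2CC3(C)C | intermediate
22 | 8-oxo analogue of the target, cis four/nine fusion (1R,4S,5R,9R) | O=C1CC[C@@H]2CC3=C(O[C@@]2(C)CC[C@@H]2[C@H]1CC2(C)C)C(C)(C)C(=O)C(C(=O)C(C)C)=C3O | intermediate
23 | 8-oxo analogue of the target, trans four/nine fusion (1R,4S,5R,9S) | O=C1CC[C@@H]2CC3=C(O[C@@]2(C)CC[C@@H]2[C@@H]1CC2(C)C)C(C)(C)C(=O)C(C(=O)C(C)C)=C3O | intermediate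
24 | CNP0497637.1 (1R,4S,5R,9S) | C=C1CC[C@@H]2CC3=C(O[C@@]2(C)CC[C@@H]2[C@@H]1CC2(C)C)C(C)(C)C(=O)C(C(=O)C(C)C)=C3O | target

**Step count**
- Total steps: 12.
- Longest linear sequence: 10 (steps 1–8, 11, 12).

**Steps most likely to fail**

*Step 4 (the new step).* The hindered enol ether may be protodesilylated faster than it adds, or the two facial preferences may be mismatched.

The fallback sets out from 6 and 7, comes back at 10, and uses a known metal-catalysed allylation instead of a conjugate addition.
- 7 is reduced with NaBH4/CeCl3 to (E)-4,4-dimethoxybut-2-en-1-ol F1.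
- Methyl chloroformate and pyridine convert this into (E)-4,4-dimethoxybut-2-enyl methyl carbonate F2.
- 6 is cleaved with MeLi to the regiodefined lithium enolate, which is exchanged with Ba(Ot-Bu)2.
- The enolate is allylated with F2 under [Ir(cod)Cl]2 and O,O′-(1,1′-binaphthyl-2,2′-diyl) N,N-bis(1-phenylethyl)phosphoramidite. This branched-selective iridium-catalysed allylic alkylation of a cyclic ketone enolate is known to build adjacent quaternary and tertiary centres.
- The product is (1R,3S,6R)-3-[(2S)-1,1-dimethoxybut-3-en-2-yl]-3,7,7-trimethylbicyclo[4.2.0]octan-2-one F3.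
- Hydroboration with 9-BBN followed by Br2/NaOMe gives 10.

*Step 11.* The tertiary enol ether may ionise under acid, closure may occur on the wrong carbonyl, or C5 may epimerise through an enol ether.

The fallback sets out from 12, comes back at 22, and closes the pyran under base by addition–elimination.
- Wet silica/oxalic acid releases (1R,4S,5S,8S,9R)-8-hydroxy-4,11,11-trimethyl-4,8-epoxybicyclo[7.2.0]undecane-5-carbaldehyde F4.
- Proline-catalysed reductive coupling of F4 with 19 and the Hantzsch ester gives 21, which is now isolated.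
- TsCl/Et3N sulfonylates the free, non-chelated enol oxygen next to CMe2 to give the enol tosylate of 21 F5.
- DBU opens the hemiketal, and the C4 alkoxide displaces tosylate at exactly that carbon to give 22.

*Step 12.* The crowded ketone may resist the ylide, or olefination may outrun the C9 equilibration.

The fallback sets out from 22, comes back at 24, and separates the two events.
- DBU in toluene equilibrates 22 to 23, which is isolated.
- Me3SiCH2Li/CeCl3 (excess, the first equivalent being spent on the enol) adds to C8 to give the 8-hydroxy-8-(trimethylsilylmethyl) adduct of 23 F6.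
- Peterson elimination with KH gives 24.

**Further compounds**
F1 | step 4 | (E)-4,4-dimethoxybut-2-en-1-ol | COC(OC)/C=C/CO
F2 | step 4 | (E)-4,4-dimethoxybut-2-enyl methyl carbonate | COC(=O)OC/C=C/C(OC)OC
F3 | step 4 | (1R,3S,6R)-3-[(2S)-1,1-dimethoxybut-3-en-2-yl]-3,7,7-trimethylbicyclo[4.2.0]octan-2-one | O=C1[C@](C)([C@H](C=C)C(OC)OC)CC[C@@H]2[C@H]1CC2(C)C
F4 | step 11 | (1R,4S,5S,8S,9R)-8-hydroxy-4,11,11-trimethyl-4,8-epoxybicyclo[7.2.0]undecane-5-carbaldehyde | O[C@@]12CC[C@H](C=O)[C@@](C)(O1)CC[C@@H]3[C@H]2CC3(C)C
F5 | step 11 | enol tosylate of 21 (tosyloxy on the ring carbon next to CMe2) | O[C@@]12CC[C@H](CC4=C(OS(=O)(=O)c5ccc(C)cc5)C(C)(C)C(=O)C(C(=O)C(C)C)=C4O)[C@@](C)(O1)CC[C@@H]3[C@H]2CC3(C)C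
F6 | step 12 | 8-hydroxy-8-(trimethylsilylmethyl) adduct of 23 (C8 configuration open) | C[Si](C)(C)CC1(O)CC[C@@H]2CC3=C(O[C@@]2(C)CC[C@@H]2[C@@H]1CC2(C)C)C(C)(C)C(=O)C(C(=O)C(C)C)=C3O
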